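**Retrosynthetic overview**

1. The 14-membered carbocycle is closed last, by ring-closing metathesis at C3=C4 of a seco-triene that already holds the 1,2-dioxane and the cis-fused α-methylene-γ-lactone.
2. The lactone comes from a 2-methylene-1,4-diol by oxidative lactonisation; the chain is cut at the (12Z)-olefin, made by a Wittig reaction of an α-peroxy methyl ketone (west fragment) with a C13 ylide (east fragment).
3. West fragment (C4–C12), from (E)-geranylacetone: perhydrolysis of a (7R,8R)-epoxide gives the C8 hydroperoxide, which opens an (11S,12S)-epoxy alcohol at C11 to close the dioxane.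
4. East fragment (C13, C14, C1–C3, C15–C17): an Evans syn-aldol with acrolein sets C1/C2; a Weinreb ketone synthesis and methylenation build the 2-propenyl unit.
5. Ring order: 1,2-dioxane, then γ-lactone, then 14-membered carbocycle.

Assumption: configuration is taken from the SMILES (1R,2R,7R,8S,11R; 3E,12Z), with ring carbons called C1–C14 (C1 carries the lactone α-carbon C15, C2 the lactone oxygen, C16 = lactone C=O, C17 = exocyclic CH2).

**West fragment**

Step 1
Reactants: 1 (5E)-6,10-dimethylundeca-5,9-dien-2-one ((E)-geranylacetone)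
Product: 2 (5E)-2,6,10-trimethylundeca-1,5,9-triene
Conditions: Ph3PCH3Br, KOtBu, THF, 0 °C to rt
Reagents that add atoms: methyltriphenylphosphonium bromide C[P+](c1ccccc1)(c1ccccc1)c1ccccc1.[Br-]
Why: Wittig methylenation of the methyl ketone supplies the 1,1-disubstituted C4 olefin used in the final metathesis.

Step 2
Reactants: 2 (5E)-2,6,10-trimethylundeca-1,5,9-triene
Product: 3 (2E,6E)-2,6,10-trimethylundeca-2,6,10-trien-1-ol
Conditions: SeO2 (cat.), t-BuOOH, salicylic acid (cat.), CH2Cl2, 0 °C to rt, stopped at partial conversion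
Reagents that add atoms: selenium dioxide O=[Se]=O (catalytic oxygen carrier); tert-butyl hydroperoxide CC(C)(C)OO (terminal oxidant)
Why: Allylic oxidation (ene reaction then [2,3]-sigmatropic shift) is selective for the E-methyl group of the terminal trisubstituted olefin and gives the E-allylic alcohol.

Step 3
Reactants: 3 (2E,6E)-2,6,10-trimethylundeca-2,6,10-trien-1-ol
Product: 4 [(2S,3S)-3-[(3E)-3,7-dimethylocta-3,7-dien-1-yl]-2-methyloxiran-2-yl]methanol
Conditions: Ti(OiPr)4 (cat.), L-(+)-diethyl tartrate, t-BuOOH, 4 Å MS, CH2Cl2, −20 °C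
Reagents that add atoms: tert-butyl hydroperoxide CC(C)(C)OO
Why: Sharpless asymmetric epoxidation touches only the allylic alcohol, and L-(+)-tartrate gives the (2S,3S)-epoxide, i.e. 11S,12S.

Step 4
Reactants: 4 [(2S,3S)-3-[(3E)-3,7-dimethylocta-3,7-dien-1-yl]-2-methyloxiran-2-yl]methanol
Product: 5 [(2S,3S)-2-methyl-3-[2-[(2R,3R)-2-methyl-3-(3-methylbut-3-en-1-yl)oxiran-2-yl]ethyl]oxiran-2-yl]methanol
Conditions: D-fructose-derived Shi ketone (0.3 equiv), KHSO5 (Oxone), K2CO3, Bu4NHSO4, MeCN/CH2(OMe)2/aq. Na2B4O7 buffer, 0 °C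
Reagents that add atoms: potassium peroxymonosulfate [K+].OOS(=O)(=O)[O-]
Why: Shi asymmetric epoxidation of the only remaining trisubstituted olefin gives the (7R,8R)-epoxide by reagent control, while the 1,1-disubstituted olefin reacts far more slowly.

Step 5
Reactants: 5 [(2S,3S)-2-methyl-3-[2-[(2R,3R)-2-methyl-3-(3-methylbut-3-en-1-yl)oxiran-2-yl]ethyl]oxiran-2-yl]methanol
Product: 6 (5R,6S)-6-hydroperoxy-8-[(2S,3S)-3-(hydroxymethyl)-3-methyloxiran-2-yl]-2,6-dimethyloct-1-en-5-ol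
Conditions: anhydrous H2O2 in Et2O (excess), H3PMo12O40 (cat.), Et2O, rt
Reagents that add atoms: hydrogen peroxide OO
Why: Acid-catalysed perhydrolysis opens the trialkyl epoxide at the tertiary carbon C8 with inversion (8S hydroperoxide, 7R alcohol), while the epoxy alcohol, deactivated by its CH2OH group, is left intact.

Step 6
Reactants: 6 (5R,6S)-6-hydroperoxy-8-[(2S,3S)-3-(hydroxymethyl)-3-methyloxiran-2-yl]-2,6-dimethyloct-1-en-5-ol
Product: 7 (2S)-2-[(3R,6S)-6-[(1R)-1-hydroxy-4-methylpent-4-en-1-yl]-6-methyl-1,2-dioxan-3-yl]propane-1,2-diol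
Conditions: Et3N, CF3CH2OH, 0 °C to rt
Reagents that add atoms: none
Why: Intramolecular 6-exo SN2 opening of the 2,3-epoxy alcohol at its distal carbon C11 by the tertiary peroxide anion closes the 1,2-dioxane with inversion, giving 11R.

Step 7
Reactants: 7 (2S)-2-[(3R,6S)-6-[(1R)-1-hydroxy-4-methylpent-4-en-1-yl]-6-methyl-1,2-dioxan-3-yl]propane-1,2-diol
Product: 8 1-[(3R,6S)-6-[(1R)-1-hydroxy-4-methylpent-4-en-1-yl]-6-methyl-1,2-dioxan-3-yl]ethan-1-one
Conditions: NaIO4, THF/H2O, 0 °C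
Reagents that add atoms: none
Why: Malaprade glycol cleavage of the 12,13-diol unveils the C12 methyl ketone without touching the peroxide or the C7 alcohol.

Step 8
Reactants: 8 1-[(3R,6S)-6-[(1R)-1-hydroxy-4-methylpent-4-en-1-yl]-6-methyl-1,2-dioxan-3-yl]ethan-1-one
Product: 9 (1R)-1-[(3S,6R)-6-acetyl-3-methyl-1,2-dioxan-3-yl]-4-methylpent-4-en-1-yl acetate
Conditions: Ac2O, Sc(OTf)3 (cat.), MeCN, −20 °C
Reagents that add atoms: acetic anhydride CC(=O)OC(C)=O
Why: Lewis acid-catalysed acetylation of the hindered C7 alcohol avoids amine bases that could trigger Kornblum–DeLaMare cleavage of the α-peroxy ketone.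

**East fragment**

Step 9
Reactants: 10 (4S)-4-benzyl-1,3-oxazolidin-2-one; 11 4-chlorobutanoyl chloride
Product: 13 (4S)-4-benzyl-3-(4-chlorobutanoyl)-1,3-oxazolidin-2-one, via lithium oxazolidinide 12 (not isolated)
Conditions: n-BuLi, THF, −78 °C; then 11, −78 to 0 °C
Reagents that add atoms: none
Why: N-acylation of the lithiated Evans auxiliary by the acid chloride.

Step 10
Reactants: 13 (4S)-4-benzyl-3-(4-chlorobutanoyl)-1,3-oxazolidin-2-one; 14 acrolein (prop-2-enal)
Product: 17 (4S)-4-benzyl-3-[(2S,3R)-2-(2-chloroethyl)-3-hydroxypent-4-enoyl]-1,3-oxazolidin-2-one, via boron enolate 15 (not isolated), via boron aldolate 16 (not isolated)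
Conditions: Bu2BOTf, Et3N, CH2Cl2, −78 to 0 °C; 14, −78 to 0 °C; then pH 7 buffer, MeOH, H2O2, 0 °C
Reagents that add atoms: none
Why: Evans syn-aldol through the Z-boron enolate and a Zimmerman–Traxler transition state, in which the (S)-benzyl auxiliary sets 2S,3R (the future C1 and C2, cis on the lactone).

Step 11
Reactants: 17 (4S)-4-benzyl-3-[(2S,3R)-2-(2-chloroethyl)-3-hydroxypent-4-enoyl]-1,3-oxazolidin-2-one
Product: 18 (2S,3R)-2-(2-chloroethyl)-3-hydroxy-N-methoxy-N-methylpent-4-enamide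
Conditions: MeONHMe·HCl, AlMe3, CH2Cl2, −15 to 0 °C
Reagents that add atoms: N,O-dimethylhydroxylamine hydrochloride CNOC.Cl
Why: Aluminium amide transamidation of the β-hydroxy imide gives the Weinreb amide and releases the auxiliary without epimerisation.

Step 12
Reactants: 18 (2S,3R)-2-(2-chloroethyl)-3-hydroxy-N-methoxy-N-methylpent-4-enamide
Product: 19 (2S,3R)-2-(2-chloroethyl)-N-methoxy-3-(methoxymethoxy)-N-methylpent-4-enamide
Conditions: MOMCl, iPr2NEt, CH2Cl2, 0 °C to rt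
Reagents that add atoms: chloromethyl methyl ether COCCl
Why: O-alkylation protects the secondary alcohol as its methoxymethyl acetal and removes the risk of the alkoxide displacing the chloride.

Step 13
Reactants: 19 (2S,3R)-2-(2-chloroethyl)-N-methoxy-3-(methoxymethoxy)-N-methylpent-4-enamide
Product: 21 (3S,4R)-3-(2-chloroethyl)-1,4-bis(methoxymethoxy)hex-5-en-2-one, via lithium hemiaminal alkoxide 20 (not isolated)
Conditions: Bu3SnCH2OCH2OCH3, n-BuLi, THF, −78 °C; then 19, −78 °C; AcOH quench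
Reagents that add atoms: tributyl[(methoxymethoxy)methyl]stannane CCCC[Sn](CCCC)(CCCC)COCOC
Why: Tin–lithium exchange gives the α-alkoxymethyllithium, which adds once to the Weinreb amide through the chelated tetrahedral intermediate to give the ketone (C15 with C16).

Step 14
Reactants: 21 (3S,4R)-3-(2-chloroethyl)-1,4-bis(methoxymethoxy)hex-5-en-2-one
Product: 22 (3R,4R)-3-(2-chloroethyl)-4-(methoxymethoxy)-2-[(methoxymethoxy)methyl]hexa-1,5-diene
Conditions: Cp2TiMe2, toluene, 65 °C, dark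
Reagents that add atoms: dimethyltitanocene C[Ti](C)(C1C=CC=C1)C1C=CC=C1
Why: Petasis methylenation with a non-basic titanium carbene installs C17 without epimerising the adjacent stereocentre or eliminating the β-alkoxy group (the descriptor changes only through CIP priorities).

Step 15
Reactants: 22 (3R,4R)-3-(2-chloroethyl)-4-(methoxymethoxy)-2-[(methoxymethoxy)methyl]hexa-1,5-diene
Product: 23 (3R,4R)-3-(2-iodoethyl)-4-(methoxymethoxy)-2-[(methoxymethoxy)methyl]hexa-1,5-diene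
Conditions: NaI, acetone, reflux
Reagents that add atoms: sodium iodide [Na+].[I-]
Why: Finkelstein halide exchange (SN2) at the primary carbon, driven by precipitation of NaCl.

Step 16
Reactants: 23 (3R,4R)-3-(2-iodoethyl)-4-(methoxymethoxy)-2-[(methoxymethoxy)methyl]hexa-1,5-diene
Product: 24 [(3R,4R)-4-(methoxymethoxy)-3-[3-(methoxymethoxy)prop-1-en-2-yl]hex-5-en-1-yl]triphenylphosphonium iodide
Conditions: PPh3, MeCN, 80 °C
Reagents that add atoms: triphenylphosphine c1ccc(cc1)P(c1ccccc1)c1ccccc1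
Why: SN2 quaternisation of triphenylphosphine by the primary iodide gives the Wittig salt.

**Coupling and end game**

Step 17
Reactants: 24 [(3R,4R)-4-(methoxymethoxy)-3-[3-(methoxymethoxy)prop-1-en-2-yl]hex-5-en-1-yl]triphenylphosphonium iodide; 9 (1R)-1-[(3S,6R)-6-acetyl-3-methyl-1,2-dioxan-3-yl]-4-methylpent-4-en-1-yl acetate
Product: 26 (1R)-1-[(3S,6R)-6-[(2Z,5R,6R)-6-(methoxymethoxy)-5-[3-(methoxymethoxy)prop-1-en-2-yl]octa-2,7-dien-2-yl]-3-methyl-1,2-dioxan-3-yl]-4-methylpent-4-en-1-yl acetate, via phosphorus ylide 25 (not isolated)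
Conditions: NaN(SiMe3)2, THF, −78 to 0 °C; then 9, −78 to −20 °C
Reagents that add atoms: none
Why: Wittig olefination of an α-oxygenated methyl ketone with a non-stabilised ylide (Still-type) places the oxygen-bearing C11 cis to the new chain and so gives the (12Z)-trisubstituted olefin.

Step 18
Reactants: 26 (1R)-1-[(3S,6R)-6-[(2Z,5R,6R)-6-(methoxymethoxy)-5-[3-(methoxymethoxy)prop-1-en-2-yl]octa-2,7-dien-2-yl]-3-methyl-1,2-dioxan-3-yl]-4-methylpent-4-en-1-yl acetate
Product: 27 (1R)-1-[(3S,6R)-6-[(2Z,5R,6R)-6-hydroxy-5-(3-hydroxyprop-1-en-2-yl)octa-2,7-dien-2-yl]-3-methyl-1,2-dioxan-3-yl]-4-methylpent-4-en-1-yl acetate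
Conditions: ZnBr2, n-PrSH, CH2Cl2, 0 °C, 10 min
Reagents that add atoms: none
Why: Lewis acid/thiol cleavage of both methoxymethyl acetals is fast and mild enough to spare the peroxide, the acetate and all stereocentres.

Step 19
Reactants: 27 (1R)-1-[(3S,6R)-6-[(2Z,5R,6R)-6-hydroxy-5-(3-hydroxyprop-1-en-2-yl)octa-2,7-dien-2-yl]-3-methyl-1,2-dioxan-3-yl]-4-methylpent-4-en-1-yl acetate
Product: 30 (1R)-1-[(3S,6R)-6-[(2Z)-4-[(2R,3R)-2-ethenyl-4-methylidene-5-oxooxolan-3-yl]but-2-en-2-yl]-3-methyl-1,2-dioxan-3-yl]-4-methylpent-4-en-1-yl acetate, via hydroxy enal 28 (not isolated), via lactol 29 (not isolated)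
Conditions: TEMPO (cat.), PhI(OAc)2, CH2Cl2, rt
Reagents that add atoms: none
Why: Oxidative lactonisation, in which TEMPO/PhI(OAc)2 oxidises the primary allylic alcohol to the enal, the C2 hydroxyl closes the lactol, and the lactol is oxidised to the α-methylene-γ-butyrolactone, cis-fused because of the Evans syn relationship.

Step 20
Reactants: 30 (1R)-1-[(3S,6R)-6-[(2Z)-4-[(2R,3R)-2-ethenyl-4-methylidene-5-oxooxolan-3-yl]but-2-en-2-yl]-3-methyl-1,2-dioxan-3-yl]-4-methylpent-4-en-1-yl acetate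
Product: 31 target (1R,2R,3E,7R,8S,11R,12Z)-7-acetoxy-8,11-epidioxycembra-3,12,15(17)-trien-16,2-olide (numbering as stated above)
Conditions: second-generation Hoveyda–Grubbs catalyst RuCl2(H2IMes)(=CH-C6H4-2-OiPr) (15 mol %), toluene (1 mM), 80 °C
Reagents that add atoms: none
Why: Ring-closing metathesis, in which the ruthenium alkylidene formed at the C3 vinyl group closes onto the 1,1-disubstituted C4 olefin with loss of ethene; the E-trisubstituted olefin is expected as the less strained geometry of the 14-membered ring, and no stereocentre is touched.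

**Compound list**

1 | (5E)-6,10-dimethylundeca-5,9-dien-2-one ((E)-geranylacetone) | CC(=O)CC/C=C(\C)CCC=C(C)C | starting material
2 | (5E)-2,6,10-trimethylundeca-1,5,9-triene | C=C(C)CC/C=C(\C)CCC=C(C)C | intermediate
3 | (2E,6E)-2,6,10-trimethylundeca-2,6,10-trien-1-ol | C=C(C)CC/C=C(\C)CC/C=C(\C)CO | intermediate
4 | [(2S,3S)-3-[(3E)-3,7-dimethylocta-3,7-dien-1-yl]-2-methyloxiran-2-yl]methanol | C=C(C)CC/C=C(\C)CC[C@@H]1O[C@@]1(C)CO | intermediate
5 | [(2S,3S)-2-methyl-3-[2-[(2R,3R)-2-methyl-3-(3-methylbut-3-en-1-yl)oxiran-2-yl]ethyl]oxiran-2-yl]methanol | C=C(C)CC[C@H]1O[C@]1(C)CC[C@@H]2O[C@@]2(C)CO | intermediate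
6 | (5R,6S)-6-hydroperoxy-8-[(2S,3S)-3-(hydroxymethyl)-3-methyloxiran-2-yl]-2,6-dimethyloct-1-en-5-ol | C=C(C)CC[C@@H](O)[C@@](C)(OO)CC[C@@H]1O[C@@]1(C)CO | intermediate
7 | (2S)-2-[(3R,6S)-6-[(1R)-1-hydroxy-4-methylpent-4-en-1-yl]-6-methyl-1,2-dioxan-3-yl]propane-1,2-diol | C=C(C)CC[C@@H](O)[C@]1(C)CC[C@@H](OO1)[C@@](C)(O)CO | intermediate
8 | 1-[(3R,6S)-6-[(1R)-1-hydroxy-4-methylpent-4-en-1-yl]-6-methyl-1,2-dioxan-3-yl]ethan-1-one | C=C(C)CC[C@@H](O)[C@]1(C)CC[C@@H](OO1)C(C)=O | intermediate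
9 | (1R)-1-[(3S,6R)-6-acetyl-3-methyl-1,2-dioxan-3-yl]-4-methylpent-4-en-1-yl acetate (west fragment) | C=C(C)CC[C@@H](OC(C)=O)[C@]1(C)CC[C@@H](OO1)C(C)=O | intermediate
10 | (4S)-4-benzyl-1,3-oxazolidin-2-one | O=C1N[C@@H](Cc2ccccc2)CO1 | starting material
11 | 4-chlorobutanoyl chloride | ClCCCC(Cl)=O | starting material
12 | lithium (4S)-4-benzyl-2-oxo-1,3-oxazolidin-3-ide | O=C1[N-][C@@H](Cc2ccccc2)CO1.[Li+] | intermediate
13 | (4S)-4-benzyl-3-(4-chlorobutanoyl)-1,3-oxazolidin-2-one | O=C(CCCCl)N1[C@@H](Cc2ccccc2)COC1=O | intermediate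
14 | acrolein (prop-2-enal) | C=CC=O | starting material
15 | dibutylboron (Z)-enolate of 13 | CCCCB(CCCC)O/C(=C\CCCl)N1[C@@H](Cc2ccccc2)COC1=O | intermediate
16 | O-dibutylboryl aldolate of 17 | CCCCB(CCCC)O[C@H](C=C)[C@H](CCCl)C(=O)N1[C@@H](Cc2ccccc2)COC1=O | intermediate
17 | (4S)-4-benzyl-3-[(2S,3R)-2-(2-chloroethyl)-3-hydroxypent-4-enoyl]-1,3-oxazolidin-2-one | O=C(N1[C@@H](Cc2ccccc2)COC1=O)[C@@H](CCCl)[C@H](O)C=C | intermediate
18 | (2S,3R)-2-(2-chloroethyl)-3-hydroxy-N-methoxy-N-methylpent-4-enamide | CON(C)C(=O)[C@@H](CCCl)[C@H](O)C=C | intermediate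
19 | (2S,3R)-2-(2-chloroethyl)-N-methoxy-3-(methoxymethoxy)-N-methylpent-4-enamide | CON(C)C(=O)[C@@H](CCCl)[C@H](OCOC)C=C | intermediate
20 | lithium alkoxide of the tetrahedral adduct of 19 with LiCH2OCH2OCH3 (hemiaminal carbon undefined) | COCOCC([O-])(N(C)OC)[C@@H](CCCl)[C@H](OCOC)C=C.[Li+] | intermediate
21 | (3S,4R)-3-(2-chloroethyl)-1,4-bis(methoxymethoxy)hex-5-en-2-one | COCOCC(=O)[C@@H](CCCl)[C@H](OCOC)C=C | intermediate
22 | (3R,4R)-3-(2-chloroethyl)-4-(methoxymethoxy)-2-[(methoxymethoxy)methyl]hexa-1,5-diene | COCOCC(=C)[C@@H](CCCl)[C@H](OCOC)C=C | intermediate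
23 | (3R,4R)-3-(2-iodoethyl)-4-(methoxymethoxy)-2-[(methoxymethoxy)methyl]hexa-1,5-diene | COCOCC(=C)[C@@H](CCI)[C@H](OCOC)C=C | intermediate
24 | [(3R,4R)-4-(methoxymethoxy)-3-[3-(methoxymethoxy)prop-1-en-2-yl]hex-5-en-1-yl]triphenylphosphonium iodide (east fragment) | COCOCC(=C)[C@@H](CC[P+](c1ccccc1)(c1ccccc1)c1ccccc1)[C@H](OCOC)C=C.[I-] | intermediate
25 | triphenylphosphonium ylide of 24 | COCOCC(=C)[C@@H](CC=P(c1ccccc1)(c1ccccc1)c1ccccc1)[C@H](OCOC)C=C | intermediate
26 | (1R)-1-[(3S,6R)-6-[(2Z,5R,6R)-6-(methoxymethoxy)-5-[3-(methoxymethoxy)prop-1-en-2-yl]octa-2,7-dien-2-yl]-3-methyl-1,2-dioxan-3-yl]-4-methylpent-4-en-1-yl acetate | C=C(C)CC[C@@H](OC(C)=O)[C@]1(C)CC[C@@H](OO1)/C(C)=C\C[C@H](C(=C)COCOC)[C@H](OCOC)C=C | intermediate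
27 | (1R)-1-[(3S,6R)-6-[(2Z,5R,6R)-6-hydroxy-5-(3-hydroxyprop-1-en-2-yl)octa-2,7-dien-2-yl]-3-methyl-1,2-dioxan-3-yl]-4-methylpent-4-en-1-yl acetate | C=C(C)CC[C@@H](OC(C)=O)[C@]1(C)CC[C@@H](OO1)/C(C)=C\C[C@H](C(=C)CO)[C@H](O)C=C | intermediate
28 | hydroxy enal: 27 with the primary CH2OH oxidised to CHO | C=C(C)CC[C@@H](OC(C)=O)[C@]1(C)CC[C@@H](OO1)/C(C)=C\C[C@H](C(=C)C=O)[C@H](O)C=C | intermediate
29 | lactol: 30 with C(OH)H in place of the lactone C=O (anomeric carbon undefined) | C=C(C)CC[C@@H](OC(C)=O)[C@]1(C)CC[C@@H](OO1)/C(C)=C\C[C@@H]2C(=C)C(O)O[C@@H]2C=C | intermediate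
30 | (1R)-1-[(3S,6R)-6-[(2Z)-4-[(2R,3R)-2-ethenyl-4-methylidene-5-oxooxolan-3-yl]but-2-en-2-yl]-3-methyl-1,2-dioxan-3-yl]-4-methylpent-4-en-1-yl acetate | C=C(C)CC[C@@H](OC(C)=O)[C@]1(C)CC[C@@H](OO1)/C(C)=C\C[C@@H]2C(=C)C(=O)O[C@@H]2C=C | intermediate
31 | (1R,2R,3E,7R,8S,11R,12Z)-7-acetoxy-8,11-epidioxycembra-3,12,15(17)-trien-16,2-olide | C=C1C(=O)O[C@@H]2/C=C(\C)CC[C@@H](OC(C)=O)[C@]3(C)CC[C@@H](OO3)/C(C)=C\C[C@H]12 | target

**Step count and risks**

Total step count: 20. Longest linear sequence: 12 steps (steps 1–8 then 17–20; the east branch, steps 9–16 then 17–20, is equally long).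

Step 20 (ring-closing metathesis). The C3 alkylidene and the 12,13-olefin form a 1,6-diene, so cyclopentene formation with loss of the west half can compete with the macrocyclisation. The E/Z ratio at C3=C4 is also not secured. Fallback: reverse the order of the two olefin-forming events, setting out from 9 and 24 and coming back at 31. Cross-metathesis of the methallyl group of 9 with the vinyl group of 24 (same ruthenium catalyst, CH2Cl2, 40 °C, excess 9) gives the E-3,4-olefin seco-ketone phosphonium iodide F1 while no 12,13-olefin exists yet. Slow addition of NaN(SiMe3)2 at high dilution forms the tethered ylide F2, which closes the ring by an intramolecular Wittig reaction on the α-peroxy ketone to give the macrocyclic bis(methoxymethyl) ether F3. ZnBr2/n-PrSH then gives the macrocyclic 2,16-diol F4, and TEMPO/PhI(OAc)2 takes it through the macrocyclic hydroxy enal F5 and the macrocyclic lactol F6 to 31.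

Step 17 (Wittig on the α-peroxy ketone). The ylide may deprotonate C11, which would epimerise it or cleave the peroxide (Kornblum–DeLaMare), and the Z-selectivity rests on the α-oxygen effect. Fallback: make the Z-olefin before the peroxide, setting out from 4 (with ylide 25) and coming back at 26. Ti(OiPr)4-mediated opening of 4 at C11 by 4-methoxybenzyl alcohol (inversion) gives the (2S,3R)-3-(4-methoxybenzyloxy)-1,2-diol F7. NaIO4 gives the α-(4-methoxybenzyloxy) methyl ketone F8, and the Wittig reaction with 25 gives the (12Z)-olefin 4-methoxybenzyl ether F9. DDQ frees the (11R)-allylic alcohol F10, and hexachloroacetone/PPh3 converts it with inversion into the (11S)-allylic chloride F11. Shi epoxidation then gives the (7R,8R)-epoxide F12 (the other trisubstituted olefin is deactivated by the allylic chlorine), and H2O2/H3PMo12O40 gives the C8 hydroperoxide F13. Cs2CO3 in DMF closes the dioxane by intramolecular SN2 displacement of chloride with inversion to give the C7 alcohol F14, which is acetylated (Ac2O, Sc(OTf)3) to 26.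

Step 6 (anionic closure of the dioxane). The 6-exo opening may be slow, or it may be diverted to a tetrahydropyran through the C7 hydroxyl, to Payne rearrangement, or to fragmentation of the β-hydroxy hydroperoxide. Fallback: drop the anionic closure and run a Brønsted acid cascade that sets out from 5 and comes back at 7. After perhydrolysis with H2O2/H3PMo12O40, camphorsulfonic acid in CH2Cl2 is added to the crude mixture so that the neutral hydroperoxide opens the protonated epoxy alcohol at C11 (exo, and away from the carbon deactivated by CH2OH). No new compound is needed.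

**Further compounds**

F0 | step 6 | none | none
F1 | step 20 | E-3,4-olefin seco-ketone phosphonium iodide (24 joined through C3 to C4 of 9; C12 still the methyl ketone) | COCOCC(=C)[C@@H](CC[P+](c1ccccc1)(c1ccccc1)c1ccccc1)[C@H](OCOC)/C=C(\C)CC[C@@H](OC(C)=O)[C@]1(C)CC[C@@H](OO1)C(C)=O.[I-]
F2 | step 20 | tethered ylide of F1 | COCOCC(=C)[C@@H](CC=P(c1ccccc1)(c1ccccc1)c1ccccc1)[C@H](OCOC)/C=C(\C)CC[C@@H](OC(C)=O)[C@]1(C)CC[C@@H](OO1)C(C)=O
F3 | step 20 | macrocyclic bis(methoxymethyl) ether (3E,12Z carbocycle; OCH2OCH3 on C2 and C16) | COCOCC(=C)[C@@H]1[C@H](OCOC)/C=C(\C)CC[C@@H](OC(C)=O)[C@]2(C)CC[C@@H](OO2)/C(C)=C\C1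
F4 | step 20 | macrocyclic 2,16-diol | OCC(=C)[C@@H]1[C@H](O)/C=C(\C)CC[C@@H](OC(C)=O)[C@]2(C)CC[C@@H](OO2)/C(C)=C\C1
F5 | step 20 | macrocyclic hydroxy enal (C16 aldehyde; C2 hydroxyl) | O=CC(=C)[C@@H]1[C@H](O)/C=C(\C)CC[C@@H](OC(C)=O)[C@]2(C)CC[C@@H](OO2)/C(C)=C\C1
F6 | step 20 | macrocyclic lactol (31 with C(OH)H in place of the lactone C=O) | C=C1C(O)O[C@@H]2/C=C(\C)CC[C@@H](OC(C)=O)[C@]3(C)CC[C@@H](OO3)/C(C)=C\C[C@H]12
F7 | step 17 | (2S,3R,6E)-3-[(4-methoxybenzyl)oxy]-2,6,10-trimethylundeca-6,10-diene-1,2-diol | C=C(C)CC/C=C(\C)CC[C@@H](OCc1ccc(OC)cc1)[C@@](C)(O)CO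
F8 | step 17 | (3R,6E)-3-[(4-methoxybenzyl)oxy]-6,10-dimethylundeca-6,10-dien-2-one | C=C(C)CC/C=C(\C)CC[C@@H](OCc1ccc(OC)cc1)C(C)=O
F9 | step 17 | (12Z)-olefin 4-methoxybenzyl ether (open chain; 7E-olefin; east part as in 26) | C=C(C)CC/C=C(\C)CC[C@@H](OCc1ccc(OC)cc1)/C(C)=C\C[C@H](C(=C)COCOC)[C@H](OCOC)C=C
F10 | step 17 | (11R)-allylic alcohol from F9 | C=C(C)CC/C=C(\C)CC[C@@H](O)/C(C)=C\C[C@H](C(=C)COCOC)[C@H](OCOC)C=C
F11 | step 17 | (11S)-allylic chloride | C=C(C)CC/C=C(\C)CC[C@H](Cl)/C(C)=C\C[C@H](C(=C)COCOC)[C@H](OCOC)C=C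
F12 | step 17 | (7R,8R)-epoxide of F11 | C=C(C)CC[C@H]1O[C@]1(C)CC[C@H](Cl)/C(C)=C\C[C@H](C(=C)COCOC)[C@H](OCOC)C=C
F13 | step 17 | (7R,8S)-7-hydroxy-8-hydroperoxide of the (11S)-chloride | C=C(C)CC[C@@H](O)[C@@](C)(OO)CC[C@H](Cl)/C(C)=C\C[C@H](C(=C)COCOC)[C@H](OCOC)C=C
F14 | step 17 | 7-deacetyl analogue of 26 (free C7 alcohol) | C=C(C)CC[C@@H](O)[C@]1(C)CC[C@@H](OO1)/C(C)=C\C[C@H](C(=C)COCOC)[C@H](OCOC)C=C
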